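## The problem

Target 24 is a C15 dibromo ether in which a cyclohexane (ring A: C5a, C6, C7, C8, C9, C9a) is trans-fused to an oxepane (ring B: O1, C2, C3, C4, C5, C5a, C9a). The ring oxygen sits on the fully substituted C9a, and C2 is an enol ether carbon with an exocyclic bromomethylidene group, O1 and Br on opposite sides (E).

There are five stereocentres. C9a and C5a define the fusion (O1 and C5 trans and equatorial, the C9a methyl axial) and must be made as a pair. C7 carries an equatorial bromide next to quaternary C6, so the chair of ring A can control it once the fusion exists. The cis-fused C3–C4 oxirane lies on the face of C5a–H but is insulated from ring A by the C5 methylene, so it needs reagent control before ring B closes.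

The alkene geometry cannot be left to equilibration, because the E isomer pushes bromine against quaternary C3; it has to come from a stereospecific addition. The bromo enol ether, the adjacent oxirane and the neopentyl-type secondary bromide do not survive acid or a late SN2 step, and a free C9a hydroxyl will open the oxirane if acid is present. These groups must therefore appear late and in a fixed order.

The enabling feature is that O1 on C9a and C5 on C5a are trans, C5a is bonded to quaternary C6, and C6 is alpha to C7, whose bromide can descend from a carbonyl. This is the pattern of an anti addition of a C6 enolate carbon and an oxygen across an E trisubstituted C9a=C5a alkene: an oxirane opened at C5a by the enolate of a C7 ketone.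

## Retrosynthesis

**24 to 23.** The O1–C2 bond and the exocyclic C–Br bond are cut together, which leads back to the epoxy alkynol 23. Closing ring B at C2–C3 or C3–C4 would first require a vinyl ether of a tertiary alcohol. A lactone-based closure would deliver C2 at the wrong oxidation level, with no stereospecific path to the E bromoalkene. Anti addition of O1 and Br across a terminal alkyne gives the E geometry by mechanism. Precursor 23 has one ring less and no enol ether. The forward step must be a 7-exo-dig closure by a tertiary hydroxyl under non-acidic conditions, because the same hydroxyl can open the oxirane.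

**23 to 19.** The alkyne terminus and the two oxirane C–O bonds are removed through 22, 21 and 20 to reach the Z allylic alcohol 19. The alkyne comes from aldehyde 21 by one-carbon homologation, which is safe because C3 is fully substituted and cannot epimerize. The oxirane comes from 19 by a hydroxyl-directed, tartrate-controlled epoxidation, so its configuration does not depend on the distant ring stereocentres. Dioxirane epoxidation of a Z enyne would save two linear steps, but it relies on a labile Z iodoenyne partner and a less tested substrate class. The tertiary oxygen stays silylated (22) until the step before cyclization, so the hydroxy oxirane 23 exists only briefly.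

**19 to 14 and 17.** The C5–C4 bond is cut between an sp3 and an sp2 carbon. This places the Z geometry in the small alkenyl iodide 17, made in one step from 15, and a Negishi coupling transfers it with retention. Building C4=C3 by olefination would need a homologated aldehyde and a Z-selective trisubstituted olefination. The C5a–C5 bond is already fixed by the key step. Iodide 14 contains only the ring A stereocentres. The forward step requires zinc insertion into the primary C–I bond in the presence of the secondary C–Br bond, which is why the tertiary hydroxyl is masked.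

**14 to 8.** These are functional group changes through 13, 12, 11 and 10. The C7 bromide is traced to the ketone of 8 through alkenyl bromide 10 and a hydrogen atom transfer hydrogenation, which places bromine equatorial under thermodynamic control. Displacement of a C7 alcohol derivative would be an SN2 reaction at a neopentyl-type carbon and is rejected. The sequence has to run before any other alkene enters the molecule. The C5 iodide comes from the silyloxymethyl group.

**8 to 6 (key disconnection).** The C6–C5a bond is cut and ring A opens to the acyclic epoxy ketone 6. Adding a methyl nucleophile to a ring A ketone at C9a would not give the axial methyl and equatorial oxygen. Aldol-type closures place no oxygen on C9a with control of C5a. The enolate opening is stereospecific: inversion at C5a and retention at C9a translate alkene geometry and oxirane configuration into the trans pair. The same step builds the quaternary C6 and leaves the C7 carbonyl. Precursor 6 has no ring and a single stereochemical element. The forward step requires C-alkylation through the more substituted enolate at the less substituted oxirane carbon.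

**6 to 1.** The C7 carbonyl is traced to an alkene C–H through alcohol 5, the silyl ether to 2, and the oxirane to the alkene of geraniol 1. Geraniol has all ten carbons of 6, the E geometry, and the allylic hydroxyl that directs the first epoxidation. Its distal trisubstituted alkene is a latent isopropyl ketone, since anti-Markovnikov hydroboration puts oxygen on the right carbon. Assembling the chain from two five-carbon pieces by enolate alkylation would take more steps and raise a regiochemical question at the ketone.

## Roads not taken

**Alternative 1:** The cut is O1–C2 viewed as an oxygen insertion. Lactone A3 would come from the trans-fused bromo decalone A2 by Baeyer–Villiger oxidation with a buffered peracid, and A2 from the Wieland–Miescher ketone A1.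
- Merits: the ring fusion and angular methyl come from an enantiopure building block. Migration of the tertiary C9a with retention is the normal regiochemistry. The ring expansion is far more dependable than the ring closure of step 17, and there is no enolate regiochemistry to worry about as in step 5. In these respects this road is better.
- Weak points: A3 arrives with C2 as a lactone carbonyl and C3 as a methine without C3–C4 unsaturation. Turning the carbonyl into the E bromomethylidene has no stereospecific solution; methylenation followed by bromination–elimination leaves the geometry to thermodynamics, which disfavours the crowded E isomer. The oxirane would then have to be introduced by dehydrogenation and chemoselective epoxidation beside an enol ether. The C7 bromide still has to be made from a ketone.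
- Comparison: the chosen plan offers an endgame in which O1–C2, the C–Br bond and the alkene geometry arise in one anti addition, with the oxirane already in place.

**Alternative 2:** The cut is O1–C9a by oxidative dearomatization. The cresol acid A4 would be oxidized by a chiral aryl iodide catalyst and a peracid in a fluorinated alcohol, and the carboxylic acid would attack the methyl-bearing para carbon to give the dienone lactone A5.
- Merits: it is the shortest way to a bicyclic core with the C9a–O stereocentre set by a catalyst from a cheap arene. On step count to ring B it beats the chosen plan.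
- Weak points: a seven-membered para-lactonization competes with other dearomatization modes and its enantioselectivity is not assured. A5 lacks the gem-dimethyl group, the bromide and the C3 methyl, and C5a is sp2. The two enone arms of the cross-conjugated dienone have to be told apart, and the trans fusion would depend on reducing a hindered alkene from the correct face. The lactone-to-bromoalkene problem of Alternative 1 remains.
- Comparison: the chosen plan sets C5a and C9a stereospecifically in one step and arrives at ring A with every substituent in place.

**Alternative 3:** The cut is C3–C4 by a Claisen ring expansion. The fused vinyl ketene acetal A6, generated by selenoxide elimination, would rearrange on heating to the seven-membered lactone A7.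
- Merits: the [3,3] shift is a well-tested way to medium-ring lactones and forms ring B with the C3 methyl attached. As a ring B closure it has better precedent than step 17.
- Weak points: A6 needs a cis diol with a vinyl group on C5a beside the gem-dimethyl carbon. The rearrangement makes C5a sp2, so the trans fusion has to be regained by hydrogenating an alkene flanked by two fully substituted carbons. C3 ends as a methine, so the oxirane requires further oxidation. The C7 oxygen would have to become an equatorial bromide at a neopentyl-type centre, and C2 is again a lactone carbonyl.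
- Comparison: the chosen plan fixes C5a by SN2 inversion and delivers the C3–C4 oxirane and the C2 oxidation level without redox corrections.

Key step: step 5

Remark: atom labels (O1, C2–C5, C5a, C6–C9, C9a) are those of the 1-benzoxepine skeleton of 24 and are used for the same atoms in every intermediate; the SMILES of 24 is read as (2E,3R,4R,5aS,7S,9aS).

## Route

Step 1
Reactants: 1 geraniol [(2E)-3,7-dimethylocta-2,6-dien-1-ol]
Product: 2 (2S,3S)-2,3-epoxygeraniol, [(2S,3S)-3-methyl-3-(4-methylpent-3-en-1-yl)oxiran-2-yl]methanol
Conditions: Ti(OiPr)4 (5 mol%), L-(+)-diethyl tartrate (7 mol%), t-BuOOH, 4 Å MS, CH2Cl2, −20 °C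
Reagents that add atoms: tert-butyl hydroperoxide, CC(C)(C)OO
Why: Sharpless asymmetric epoxidation; the allylic hydroxyl directs the titanium tartrate peroxide to the C9a=C5a alkene only, and L-(+)-tartrate selects the face that gives the (2S,3S) oxirane, which fixes C9a and, after inversion in step 5, C5a.

Step 2
Reactants: 2 (2S,3S)-2,3-epoxygeraniol
Product: 3 tert-butyl{[(2S,3S)-3-methyl-3-(4-methylpent-3-en-1-yl)oxiran-2-yl]methoxy}diphenylsilane
Conditions: TBDPSCl, imidazole, DMF, 0 °C to rt
Reagents that add atoms: tert-butyl(chloro)diphenylsilane, CC(C)(C)[Si](Cl)(c1ccccc1)c1ccccc1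
Why: Standard silylation of a primary alcohol; a base-stable ether is needed so that no primary alkoxide can start a Payne rearrangement under the basic conditions of step 5.

Step 3
Reactants: 3 tert-butyl{[(2S,3S)-3-methyl-3-(4-methylpent-3-en-1-yl)oxiran-2-yl]methoxy}diphenylsilane
Product: 5 1-[(2S,3S)-3-{[tert-butyl(diphenyl)silyl]oxymethyl}-2-methyloxiran-2-yl]-4-methylpentan-3-ol (both C3 epimers), via alkylborane 4 (not isolated)
Conditions: 9-BBN, THF, 60 °C; then 3 M NaOH, 30% H2O2, 0 °C to rt
Reagents that add atoms: hydrogen peroxide, OO; 9-borabicyclo[3.3.1]nonane, B1C2CCCC1CCC2 (boron and cage of intermediate 4 only)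
Why: Hydroboration–oxidation; boron adds to the less substituted carbon of the trisubstituted alkene, so oxygen ends on the future C7 next to an isopropyl group, and 9-BBN leaves the oxirane and silyl ether alone. The new carbinol centre is not controlled and is erased in step 4.

Step 4
Reactants: 5 1-[(2S,3S)-3-{[tert-butyl(diphenyl)silyl]oxymethyl}-2-methyloxiran-2-yl]-4-methylpentan-3-ol
Product: 6 1-[(2S,3S)-3-{[tert-butyl(diphenyl)silyl]oxymethyl}-2-methyloxiran-2-yl]-4-methylpentan-3-one
Conditions: Dess–Martin periodinane, NaHCO3, CH2Cl2, 0 °C to rt
Reagents that add atoms: none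
Why: Dess–Martin oxidation of a secondary alcohol under buffered, non-acidic conditions that the trisubstituted oxirane tolerates; both epimers of 5 converge on one ketone.

Step 5
Reactants: 6 1-[(2S,3S)-3-{[tert-butyl(diphenyl)silyl]oxymethyl}-2-methyloxiran-2-yl]-4-methylpentan-3-one
Product: 8 (3R,4S)-3-{[tert-butyl(diphenyl)silyl]oxymethyl}-4-hydroxy-2,2,4-trimethylcyclohexan-1-one, via potassium enolate 7 (not isolated)
Conditions: KOtBu (2 equiv), t-BuOH, 60 °C; aq NH4Cl
Reagents that add atoms: none
Why: KOtBu in t-BuOH equilibrates the enolates of 6, and the tetrasubstituted potassium enolate 7 attacks the secondary oxirane carbon C5a from the side opposite its C–O bond, forming C6–C5a and closing ring A; the C9a alkoxide is protonated on work-up. The closest known reaction type is the intramolecular alkylation of ketone enolates and nitrile anions by epoxides (Stork epoxynitrile cyclization). Ring A closes as a six-membered enolendo ring with endo-mode opening of the oxirane, both oxirane carbons becoming ring atoms. C5a is set by inversion and C9a keeps its configuration, so both follow from the E geometry of 1 and the tartrate of step 1, and a chair transition state places oxygen and the silyloxymethyl group trans and equatorial with the methyl axial. C6 becomes quaternary but is not a stereocentre. The step needs C- over O-alkylation and reaction through the more substituted enolate: a potassium enolate in a hydrogen-bonding solvent favours carbon attack, the five-membered alternative at C9a is an enolendo attack on a fully substituted carbon, and the methylene (C8) enolate has only a three-membered closure at that same hindered carbon or a four-membered one and can revert to the ketone. The silyl ether prevents a Payne rearrangement that would scramble C5a.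

Step 6
Reactants: 8 (3R,4S)-3-{[tert-butyl(diphenyl)silyl]oxymethyl}-4-hydroxy-2,2,4-trimethylcyclohexan-1-one
Product: 10 (1S,6R)-4-bromo-6-{[tert-butyl(diphenyl)silyl]oxymethyl}-1,5,5-trimethylcyclohex-3-en-1-ol, via hydrazone 9 (not isolated)
Conditions: N2H4·H2O, Et3N, EtOH, 80 °C; evaporate; then NBS, pyridine, −10 to 0 °C
Reagents that add atoms: N-bromosuccinimide, O=C1CCC(=O)N1Br; hydrazine, NN (nitrogen atoms of intermediate 9 only)
Why: Hydrazone formation followed by oxidative bromination (Barton-type vinyl halide synthesis); after loss of N2 a proton can only leave from C8, because C6 is quaternary, so the alkenyl bromide forms with one regiochemistry and no stereocentre is touched.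

Step 7
Reactants: 10 (1S,6R)-4-bromo-6-{[tert-butyl(diphenyl)silyl]oxymethyl}-1,5,5-trimethylcyclohex-3-en-1-ol
Product: 11 (1S,2R,4S)-4-bromo-2-{[tert-butyl(diphenyl)silyl]oxymethyl}-1,3,3-trimethylcyclohexan-1-ol
Conditions: Mn(dpm)3 (10 mol%), PhSiH3, t-BuOOH, i-PrOH, rt
Reagents that add atoms: none
Why: Hydrogen atom transfer hydrogenation of an alkenyl halide by a trivalent manganese hydride; H adds to C8 and the α-bromo radical at C7 accepts its hydrogen on the axial face, which should give the thermodynamically preferred equatorial bromide (7S) without C–Br cleavage.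

Step 8
Reactants: 11 (1S,2R,4S)-4-bromo-2-{[tert-butyl(diphenyl)silyl]oxymethyl}-1,3,3-trimethylcyclohexan-1-ol
Product: 12 (1S,2R,4S)-4-bromo-2-(hydroxymethyl)-1,3,3-trimethylcyclohexan-1-ol
Conditions: TBAF, THF, 0 °C to rt
Reagents that add atoms: none
Why: Fluoride-mediated desilylation; the equatorial neopentyl-type bromide has no anti-periplanar hydrogen and is too hindered for substitution, so it should survive the basic fluoride.

Step 9
Reactants: 12 (1S,2R,4S)-4-bromo-2-(hydroxymethyl)-1,3,3-trimethylcyclohexan-1-ol
Product: 13 (1S,2S,4S)-4-bromo-2-(iodomethyl)-1,3,3-trimethylcyclohexan-1-ol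
Conditions: I2, PPh3, imidazole, toluene/MeCN, 0 to 60 °C
Reagents that add atoms: iodine, II
Why: Appel-type iodination; only the primary hydroxyl forms an alkoxyphosphonium ion that iodide can displace, and the tertiary hydroxyl is left alone (the C2 descriptor changes only because of CIP priorities).

Step 10
Reactants: 13 (1S,2S,4S)-4-bromo-2-(iodomethyl)-1,3,3-trimethylcyclohexan-1-ol
Product: 14 {[(1S,2S,4S)-4-bromo-2-(iodomethyl)-1,3,3-trimethylcyclohexyl]oxy}triethylsilane
Conditions: TESOTf, 2,6-lutidine, CH2Cl2, −78 to 0 °C
Reagents that add atoms: triethylsilyl trifluoromethanesulfonate, CC[Si](CC)(CC)OS(=O)(=O)C(F)(F)F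
Why: Silylation of a hindered tertiary alcohol with a silyl triflate; the masked oxygen can neither protonate the alkylzinc of step 12 nor open the oxirane made in step 13.

Step 11
Reactants: 15 prop-2-yn-1-ol
Product: 17 (2Z)-3-iodo-2-methylprop-2-en-1-ol, via alkenylmagnesium bromide 16 (not isolated)
Conditions: MeMgBr (2.5 equiv), CuI (10 mol%), THF, −10 °C to rt; then I2, −10 °C
Reagents that add atoms: methylmagnesium bromide, C[Mg]Br; iodine, II
Why: Copper-catalysed anti-carbomagnesiation of a propargylic alkoxide; methyl adds to the internal carbon and magnesium ends on the terminal carbon cis to the oxygen through a five-membered chelate, and iodinolysis with retention gives the Z iodide.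

Step 12
Reactants: 14 {[(1S,2S,4S)-4-bromo-2-(iodomethyl)-1,3,3-trimethylcyclohexyl]oxy}triethylsilane; 17 (2Z)-3-iodo-2-methylprop-2-en-1-ol
Product: 19 (2Z)-4-[(1S,3S,6S)-3-bromo-2,2,6-trimethyl-6-(triethylsilyloxy)cyclohexyl]-2-methylbut-2-en-1-ol, via alkylzinc iodide 18 (not isolated)
Conditions: Zn dust (activated with BrCH2CH2Br/Me3SiCl), LiCl, THF, 25–30 °C; then 17 (1.3 equiv), Pd(OAc)2 (3 mol%), SPhos (6 mol%), THF, rt
Reagents that add atoms: none
Why: Zinc inserts into the primary C–I bond and not into the hindered secondary C–Br bond, and the Negishi coupling at zerovalent palladium keeps the geometry of 17, so C5 and the hydroxymethyl carbon (future C2) are cis. The SPhos catalyst should couple faster than the alkylzinc is protonated by the free hydroxyl.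

Step 13
Reactants: 19 (2Z)-4-[(1S,3S,6S)-3-bromo-2,2,6-trimethyl-6-(triethylsilyloxy)cyclohexyl]-2-methylbut-2-en-1-ol
Product: 20 [(2S,3R)-3-{[(1S,3S,6S)-3-bromo-2,2,6-trimethyl-6-(triethylsilyloxy)cyclohexyl]methyl}-2-methyloxiran-2-yl]methanol
Conditions: Ti(OiPr)4 (20 mol%), L-(+)-diethyl tartrate (24 mol%), t-BuOOH, 4 Å MS, CH2Cl2, −20 °C
Reagents that add atoms: tert-butyl hydroperoxide, CC(C)(C)OO
Why: Sharpless asymmetric epoxidation of a Z-configured 2-methyl allylic alcohol; L-(+)-tartrate delivers oxygen to the face that becomes syn to C5a–H in 24 (C3 and C4 set by reagent control), and the silyl ether keeps the tertiary oxygen away from the titanium centre and the new oxirane.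

Step 14
Reactants: 20 [(2S,3R)-3-{[(1S,3S,6S)-3-bromo-2,2,6-trimethyl-6-(triethylsilyloxy)cyclohexyl]methyl}-2-methyloxiran-2-yl]methanol
Product: 21 (2R,3R)-3-{[(1S,3S,6S)-3-bromo-2,2,6-trimethyl-6-(triethylsilyloxy)cyclohexyl]methyl}-2-methyloxirane-2-carbaldehyde
Conditions: Dess–Martin periodinane, NaHCO3, CH2Cl2, 0 °C to rt
Reagents that add atoms: none
Why: Dess–Martin oxidation of an epoxy alcohol to the epoxy aldehyde under buffered conditions; the α-carbon is fully substituted, so nothing can epimerize (the descriptor change at C2 of the oxirane is a CIP effect).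

Step 15
Reactants: 21 (2R,3R)-3-{[(1S,3S,6S)-3-bromo-2,2,6-trimethyl-6-(triethylsilyloxy)cyclohexyl]methyl}-2-methyloxirane-2-carbaldehyde
Product: 22 {[(1S,2S,4S)-4-bromo-2-{[(2R,3S)-3-ethynyl-3-methyloxiran-2-yl]methyl}-1,3,3-trimethylcyclohexyl]oxy}triethylsilane
Conditions: dimethyl (1-diazo-2-oxopropyl)phosphonate, K2CO3, MeOH, 0 °C to rt
Reagents that add atoms: dimethyl (1-diazo-2-oxopropyl)phosphonate (Ohira–Bestmann reagent), CC(=O)C(=[N+]=[N-])P(=O)(OC)OC
Why: Seyferth–Gilbert homologation with the Ohira–Bestmann reagent; the aldehyde carbon becomes the internal alkyne carbon C2 and the reagent supplies the terminal carbon, while the oxirane, silyl ether and hindered bromide tolerate K2CO3 in MeOH.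

Step 16
Reactants: 22 {[(1S,2S,4S)-4-bromo-2-{[(2R,3S)-3-ethynyl-3-methyloxiran-2-yl]methyl}-1,3,3-trimethylcyclohexyl]oxy}triethylsilane
Product: 23 (1S,2S,4S)-4-bromo-2-{[(2R,3S)-3-ethynyl-3-methyloxiran-2-yl]methyl}-1,3,3-trimethylcyclohexan-1-ol
Conditions: TBAF, THF, 0 °C
Reagents that add atoms: none
Why: Fluoride cleaves the Si–O bond of the tertiary silyl ether under non-acidic conditions, which is what the hydroxy oxirane needs; the product is taken on without exposure to acid.

Step 17
Reactants: 23 (1S,2S,4S)-4-bromo-2-{[(2R,3S)-3-ethynyl-3-methyloxiran-2-yl]methyl}-1,3,3-trimethylcyclohexan-1-ol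
Product: 24 (2E,3R,4R,5aS,7S,9aS)-7-bromo-2-(bromomethylidene)-3,4-epoxy-3,6,6,9a-tetramethyldecahydro-1-benzoxepine (CNP0375295.1)
Conditions: NBS, NaHCO3, MeCN, 0 °C to rt, dark
Reagents that add atoms: N-bromosuccinimide, O=C1CCC(=O)N1Br
Why: Proposed new method: Br+ from NBS activates the terminal alkyne and the C9a hydroxyl, held close by the trans-diequatorial fusion and the cis oxirane, attacks the internal carbon C2 in a 7-exo-dig anti addition, so O1 and Br end up trans (E) and ring B closes in the same event; the closest known reaction type is the exo-dig halocyclization of alkynols and alkynoic acids to E-halomethylidene five- and six-membered ethers and lactones, together with bromoetherification of alkenols to oxepanes; no new stereocentre forms, Markovnikov attack at the internal carbon is the only electronically reasonable mode, and solid NaHCO3 keeps the hydroxy oxirane from acid-induced opening.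

## Compound list

1 | geraniol, (2E)-3,7-dimethylocta-2,6-dien-1-ol | CC(C)=CCC/C(C)=C/CO | starting material
2 | (2S,3S)-2,3-epoxygeraniol, [(2S,3S)-3-methyl-3-(4-methylpent-3-en-1-yl)oxiran-2-yl]methanol | CC(C)=CCC[C@]1(C)O[C@H]1CO | intermediate
3 | tert-butyl{[(2S,3S)-3-methyl-3-(4-methylpent-3-en-1-yl)oxiran-2-yl]methoxy}diphenylsilane | CC(C)=CCC[C@]1(C)O[C@H]1CO[Si](c1ccccc1)(c1ccccc1)C(C)(C)C | intermediate
4 | B-alkyl-9-borabicyclo[3.3.1]nonane from 3 (boron on the carbon next to the isopropyl group, both epimers) | CC(C)C(CC[C@]1(C)O[C@H]1CO[Si](c1ccccc1)(c1ccccc1)C(C)(C)C)B1C2CCCC1CCC2 | intermediate (not isolated)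
5 | 1-[(2S,3S)-3-{[tert-butyl(diphenyl)silyl]oxymethyl}-2-methyloxiran-2-yl]-4-methylpentan-3-ol (both C3 epimers) | CC(C)C(O)CC[C@]1(C)O[C@H]1CO[Si](c1ccccc1)(c1ccccc1)C(C)(C)C | intermediate
6 | 1-[(2S,3S)-3-{[tert-butyl(diphenyl)silyl]oxymethyl}-2-methyloxiran-2-yl]-4-methylpentan-3-one | CC(C)C(=O)CC[C@]1(C)O[C@H]1CO[Si](c1ccccc1)(c1ccccc1)C(C)(C)C | intermediate
7 | tetrasubstituted potassium enolate of 6 (C6=C7) | CC(C)=C([O-])CC[C@]1(C)O[C@H]1CO[Si](c1ccccc1)(c1ccccc1)C(C)(C)C.[K+] | intermediate (not isolated)
8 | (3R,4S)-3-{[tert-butyl(diphenyl)silyl]oxymethyl}-4-hydroxy-2,2,4-trimethylcyclohexan-1-one | CC1(C)C(=O)CC[C@](C)(O)[C@H]1CO[Si](c1ccccc1)(c1ccccc1)C(C)(C)C | intermediate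
9 | hydrazone of 8 | CC1(C)C(=NN)CC[C@](C)(O)[C@H]1CO[Si](c1ccccc1)(c1ccccc1)C(C)(C)C | intermediate (not isolated)
10 | (1S,6R)-4-bromo-6-{[tert-butyl(diphenyl)silyl]oxymethyl}-1,5,5-trimethylcyclohex-3-en-1-ol | CC1(C)C(Br)=CC[C@](C)(O)[C@H]1CO[Si](c1ccccc1)(c1ccccc1)C(C)(C)C | intermediate
11 | (1S,2R,4S)-4-bromo-2-{[tert-butyl(diphenyl)silyl]oxymethyl}-1,3,3-trimethylcyclohexan-1-ol | CC1(C)[C@@H](Br)CC[C@](C)(O)[C@H]1CO[Si](c1ccccc1)(c1ccccc1)C(C)(C)C | intermediate
12 | (1S,2R,4S)-4-bromo-2-(hydroxymethyl)-1,3,3-trimethylcyclohexan-1-ol | CC1(C)[C@@H](Br)CC[C@](C)(O)[C@H]1CO | intermediate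
13 | (1S,2S,4S)-4-bromo-2-(iodomethyl)-1,3,3-trimethylcyclohexan-1-ol | CC1(C)[C@@H](Br)CC[C@](C)(O)[C@H]1CI | intermediate
14 | {[(1S,2S,4S)-4-bromo-2-(iodomethyl)-1,3,3-trimethylcyclohexyl]oxy}triethylsilane | CC1(C)[C@@H](Br)CC[C@](C)(O[Si](CC)(CC)CC)[C@H]1CI | intermediate
15 | prop-2-yn-1-ol | C#CCO | starting material
16 | (Z)-[3-(bromomagnesiooxy)-2-methylprop-1-en-1-yl]magnesium bromide | Br[Mg]OC/C(C)=C\[Mg]Br | intermediate (not isolated)
17 | (2Z)-3-iodo-2-methylprop-2-en-1-ol | OC/C(C)=C\I | intermediate
18 | alkylzinc iodide from 14 (zinc on C5) | CC1(C)[C@@H](Br)CC[C@](C)(O[Si](CC)(CC)CC)[C@H]1C[Zn]I | intermediate (not isolated)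
19 | (2Z)-4-[(1S,3S,6S)-3-bromo-2,2,6-trimethyl-6-(triethylsilyloxy)cyclohexyl]-2-methylbut-2-en-1-ol | CC1(C)[C@@H](Br)CC[C@](C)(O[Si](CC)(CC)CC)[C@H]1C/C=C(C)\CO | intermediate
20 | [(2S,3R)-3-{[(1S,3S,6S)-3-bromo-2,2,6-trimethyl-6-(triethylsilyloxy)cyclohexyl]methyl}-2-methyloxiran-2-yl]methanol | CC1(C)[C@@H](Br)CC[C@](C)(O[Si](CC)(CC)CC)[C@H]1C[C@H]2O[C@@]2(C)CO | intermediate
21 | (2R,3R)-3-{[(1S,3S,6S)-3-bromo-2,2,6-trimethyl-6-(triethylsilyloxy)cyclohexyl]methyl}-2-methyloxirane-2-carbaldehyde | CC1(C)[C@@H](Br)CC[C@](C)(O[Si](CC)(CC)CC)[C@H]1C[C@H]2O[C@@]2(C)C=O | intermediate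
22 | {[(1S,2S,4S)-4-bromo-2-{[(2R,3S)-3-ethynyl-3-methyloxiran-2-yl]methyl}-1,3,3-trimethylcyclohexyl]oxy}triethylsilane | CC1(C)[C@@H](Br)CC[C@](C)(O[Si](CC)(CC)CC)[C@H]1C[C@H]2O[C@@]2(C)C#C | intermediate
23 | (1S,2S,4S)-4-bromo-2-{[(2R,3S)-3-ethynyl-3-methyloxiran-2-yl]methyl}-1,3,3-trimethylcyclohexan-1-ol | CC1(C)[C@@H](Br)CC[C@](C)(O)[C@H]1C[C@H]2O[C@@]2(C)C#C | intermediate
24 | (2E,3R,4R,5aS,7S,9aS)-7-bromo-2-(bromomethylidene)-3,4-epoxy-3,6,6,9a-tetramethyldecahydro-1-benzoxepine (CNP0375295.1) | CC1(C)[C@@H](Br)CC[C@]2(C)O/C(=C/Br)[C@]3(C)O[C@@H]3C[C@@H]12 | target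

Total step count: 17. Longest linear sequence: 16 steps (1 to 24 through steps 1–10 and 12–17); step 11 supplies the side-chain iodide 17.

## Least certain steps

**Step 17 (Proposed new method).**
- What may go wrong: the seven-membered closure may be too slow on an alkyne deactivated by the neighbouring oxirane. Bromination of the acetylenic C–H, or opening of the oxirane by the C9a hydroxyl once traces of acid appear, could then take over.
- Fallback: it sets out from 23 and uses the known oxymercuration–halodemercuration route to E-halomethylidene heterocycles. Hg(OCOCF3)2 in CH2Cl2 at 0 °C, with divalent mercury as a much stronger alkyne activator, followed by aqueous NaCl, should give by anti addition the (E)-alkenylmercury chloride F1. Bromodemercuration of F1 with NBS in MeCN, which proceeds with retention, returns to the route at 24.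

**Step 5 (key step).**
- What may go wrong: alkylation may run through the methylene (C8) enolate, closing a three-membered ring at C9a, and the enolate oxygen may alkylate instead of carbon. Partial migration of the silyl group to the new tertiary alkoxide would be harmless, since both silyl isomers converge at 12.
- Fallback: it sets out from 6 and blocks C8. Tert-butoxybis(dimethylamino)methane (Bredereck's reagent) in toluene at 80 °C condenses only at the methylene to give the dimethylaminomethylene ketone F2. KHMDS in THF can then deprotonate only C6, and cyclization should give the blocked ketol F3. Hydrolysis with aqueous AcOH/NaOAc and deformylation with K2CO3 in MeOH/H2O return to the route at 8.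

**Step 6.**
- What may go wrong: condensation of hydrazine with the hindered carbonyl may be slow. In the cationic stage after loss of N2, capture of a second bromide, a methyl shift from C6, or transannular capture by the C9a hydroxyl may compete with loss of the C8 proton.
- Fallback: it sets out from 8. KHMDS (2.2 equiv) and N-phenylbis(trifluoromethanesulfonimide) in THF at −78 °C give the enol triflate F4, with regiochemistry fixed by the quaternary C6. Ni(cod)2-catalysed triflate–bromide exchange with LiBr in DMA/THF returns to the route at 10.

**Step 12.**
- What may go wrong: zinc insertion into the β-branched primary iodide may be slow, which invites insertion at the secondary bromide on warming. The alkylzinc may be protonated by the hydroxyl of 17 before it couples.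
- Fallback: it sets out from 14 and changes the nucleophile to boron. Lithium–iodine exchange with t-BuLi in Et2O at −78 °C in the presence of 9-methoxy-9-borabicyclo[3.3.1]nonane gives the lithium borinate F5. Suzuki–Miyaura coupling of F5 with 17 [PdCl2(dppf), K3PO4, DMF/H2O, rt], which tolerates the free hydroxyl, returns to the route at 19.

**Step 13.**
- What may go wrong: Z allylic alcohols are the slow substrate class for the titanium tartrate system, so facial selectivity may be poor and long exposure to the Lewis acid may open the product.
- Fallback: it sets out from 19 and uses dioxirane chemistry instead. Shi epoxidation with the D-fructose-derived ketone (Oxone, K2CO3 buffer, MeCN/dimethoxymethane/H2O, 0 °C) should, by the spiro transition state model, deliver oxygen to the same face. It returns to the route directly at 20 without a new intermediate.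

## Further compounds

F1 | step 17 | (E)-alkenylmercury chloride of the ring B enol ether (chloromercurio group in place of the vinylic bromine of 24) | CC1(C)[C@@H](Br)CC[C@]2(C)O/C(=C/[Hg]Cl)[C@]3(C)O[C@@H]3C[C@@H]12
F2 | step 5 | (E)-2-(dimethylaminomethylidene) derivative of 6 (blocking group on C8) | CC(C)C(=O)/C(=C/N(C)C)C[C@]1(C)O[C@H]1CO[Si](c1ccccc1)(c1ccccc1)C(C)(C)C
F3 | step 5 | (E)-6-(dimethylaminomethylidene) derivative of ketol 8 | CC1(C)C(=O)/C(=C/N(C)C)C[C@](C)(O)[C@H]1CO[Si](c1ccccc1)(c1ccccc1)C(C)(C)C
F4 | step 6 | enol triflate of 8 (C7–OTf, C7=C8) | CC1(C)C(OS(=O)(=O)C(F)(F)F)=CC[C@](C)(O)[C@H]1CO[Si](c1ccccc1)(c1ccccc1)C(C)(C)C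
F5 | step 12 | lithium B-alkyl-B-methoxy-9-borabicyclo[3.3.1]nonane borinate from 14 (boron on C5) | CC1(C)[C@@H](Br)CC[C@](C)(O[Si](CC)(CC)CC)[C@H]1C[B-]2(OC)C3CCCC2CCC3.[Li+]
F0 | step 13 | none | none
A1 | alternative 1 | (S)-Wieland–Miescher ketone, (8aS)-8a-methyl-3,4,8,8a-tetrahydronaphthalene-1,6(2H,7H)-dione | C[C@]12CCC(=O)C=C1CCCC2=O
A2 | alternative 1 | trans-fused 6-bromo-2,5,5,8a-tetramethyloctahydronaphthalen-1(2H)-one | CC1(C)[C@@H](Br)CC[C@]2(C)C(=O)[C@H](C)CC[C@@H]12
A3 | alternative 1 | 7-bromo-3,6,6,9a-tetramethyloctahydro-1-benzoxepin-2(3H)-one | CC1(C)[C@@H](Br)CC[C@]2(C)OC(=O)[C@H](C)CC[C@@H]12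
A4 | alternative 2 | 4-(5-hydroxy-2-methylphenyl)butanoic acid | Cc1ccc(O)cc1CCCC(=O)O
A5 | alternative 2 | dienone-fused seven-membered lactone, 9a-methyl-4,5-dihydro-1-benzoxepine-2,7(3H,9aH)-dione | O=C1C=C2CCCC(=O)O[C@@]2(C)C=C1
A6 | alternative 3 | cis-fused 2-ethylidene-1,3-dioxolane on C9a–C5a with a vinyl group on C5a and a silyloxy group on C7 | CC1(C)[C@@H](O[Si](C)(C)C(C)(C)C)CC[C@]2(C)OC(=CC)O[C@]12C=C
A7 | alternative 3 | seven-membered lactone with C5=C5a alkene, C3 methyl and C7 silyl ether | CC1(C)[C@@H](O[Si](C)(C)C(C)(C)C)CC[C@]2(C)OC(=O)[C@H](C)CC=C12
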